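**Plan**

- Retrosynthetic cuts, in order: the two acetates; the furan ring at C3–C1' and C2–O2' (a 2-aminochromone plus the ring B para-quinone); the pyranone O1–C8a bond (aryl fluoride plus amide-enolate oxygen); the C6 methyl and the C4a carbonyl carbon (two ring lithiations); and the ring A chromene, at the bond between its two olefinic carbons and at the bond from the pyran oxygen to C7.
- Enabling feature: in ring A the carbon C8 that carries the chromene CH lies between the two oxygen-bearing carbons C7 and C8a. Written as a formyl carbon between two equivalent C–F carbons, ring A is a symmetric 2,6-difluorobenzaldehyde. A three-atom C,O-dianion (LiCH2CMe2OLi) can then bridge the formyl carbon and one C–F carbon in a [3+3] annulation, and the second fluorine stays as the later site of the pyranone oxygen, so no angular/linear or 6-methyl/8-methyl ambiguity arises.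
- Forward order: ring A dimethylpyran (key step, then dehydration); formyl and methyl by lithiation; pyranone by SNAr; ring B pyran built separately on 2,5-dimethoxyphenol and oxidised to the quinone; furan ring last.
- Stereochemistry: both carbinol centres come from a Jacobsen epoxidation of the ring B chromene (catalyst control) and anti opening of the epoxide by water at the benzylic carbon. This is done before the fragments are joined, so the ring A chromene olefin is never exposed to the epoxidation.

Key step: step 2

Remark: (R,R)-(salen)MnCl is taken to give the (3R,4R)-epoxide of a 2,2-dimethyl-2H-chromene, the sense established for this substrate class.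
Remark: 2,5-dimethoxyphenol is taken as a catalogue compound.
Remark: ring A and the pyranone carry chromone locants (O1, C2–C4, C4a–C8a), ring B carries primed locants, and the bicyclic chromene and chroman intermediates carry chromene locants.

**Route**

Step 1
Reactants: 1 2,6-difluoro-4-hydroxybenzaldehyde
Product: 2 2,6-difluoro-4-(methoxymethoxy)benzaldehyde
Conditions: MOMCl, iPr2NEt, CH2Cl2, 0 °C → rt
Reagents that add atoms: chloromethyl methyl ether, COCCl
Why: O-alkylation of the acidic phenol (Williamson-type) should give the MOM ether, which removes the deactivating phenoxide, survives organolithium reagents and later directs ring lithiation.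

Step 2
Reactants: 2 2,6-difluoro-4-(methoxymethoxy)benzaldehyde; 3 1-chloro-2-methylpropan-2-ol
Product: 6 5-fluoro-7-(methoxymethoxy)-2,2-dimethylchroman-4-ol (racemic), via β-lithio alkoxide LiCH2CMe2OLi 4 (not isolated), via dilithium diolate adduct 5 (not isolated)
Conditions: 3, n-BuLi, THF, −78 °C; Li powder, 4,4'-di-tert-butylbiphenyl (cat.), −78 °C, cannula filtration; 2, −78 °C; then KN(SiMe3)2, DMPU, −78 → 60 °C; aq. NH4Cl
Reagents that add atoms: none
Why: The dianion LiCH2C(CH3)2OLi, which persists at −78 °C, adds through carbon to the formyl group of 2 (1,2-addition of an alkyllithium to an aryl aldehyde) and so forms the bond between the benzylic carbon and the methylene carbon. The tertiary alkoxide that the reagent brings along then lies within reach of either ortho C–F carbon and, after exchange of its counter-ion for potassium in DMPU, attacks one of them in an intramolecular SNAr reaction through a Meisenheimer complex that the meta fluorine and the meta acetal oxygen stabilise inductively, with loss of fluoride. The closest known reaction types are the addition of β-lithio alkoxides to aldehydes and the base-mediated cyclisation of 3-(2-fluoroaryl)propanols to chromans, run here in one flask as a formal [3+3] annulation. The only ring closed is the dihydropyran, in the 6-exo-trig mode (the attacked arene carbon is the trigonal centre and the electron pair moves to ring positions outside the new ring). The new carbinol centre C4 forms without control and is removed by the dehydration in step 3. The step needs carbonyl addition before any attack on C–F (secured by the −78 °C addition) and ring closure through the right oxygen (the benzylic alkoxide could only give a four-membered ring); it has no regiochemical issue, because the two C–F carbons of 2 are equivalent by symmetry.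

Step 3
Reactants: 6 5-fluoro-7-(methoxymethoxy)-2,2-dimethylchroman-4-ol
Product: 7 5-fluoro-7-(methoxymethoxy)-2,2-dimethyl-2H-chromene
Conditions: Burgess reagent (Et3N+–SO2–N−–CO2Me), toluene, 70 °C
Reagents that add atoms: none
Why: Burgess dehydration (syn elimination of the benzylic sulfamate toward the only β-hydrogens, at C3) should give the chromene double bond under neutral conditions that leave the MOM acetal intact.

Step 4
Reactants: 7 5-fluoro-7-(methoxymethoxy)-2,2-dimethyl-2H-chromene
Product: 9 5-fluoro-7-(methoxymethoxy)-2,2,8-trimethyl-2H-chromene-6-carbaldehyde, via lithium α-amino alkoxide 8 (not isolated)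
Conditions: s-BuLi, THF, −78 °C; DMF; then s-BuLi, TMEDA, −78 → −50 °C; MeI; aq. NH4Cl
Reagents that add atoms: N,N-dimethylformamide, CN(C)C=O; iodomethane, CI
Why: Directed ortho-metalation should first remove the most acidic ring hydrogen (C6, between F and OMOM) and the DMF quench gives a lithium α-amino alkoxide that is inert to more base, so a second metalation at the only remaining ring hydrogen (C8, between OMOM and the pyran oxygen) and methylation can follow before work-up releases the aldehyde.

Step 5
Reactants: 9 5-fluoro-7-(methoxymethoxy)-2,2,8-trimethyl-2H-chromene-6-carbaldehyde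
Product: 10 5-fluoro-7-(methoxymethoxy)-2,2,8-trimethyl-2H-chromene-6-carboxylic acid
Conditions: NaClO2, NaH2PO4, 2-methylbut-2-ene, t-BuOH/H2O, rt
Reagents that add atoms: sodium chlorite, [Na+].[O-]Cl=O
Why: Pinnick oxidation should convert the hindered aryl aldehyde into the acid while the alkene scavenger takes up HOCl, so the chromene olefin and the MOM acetal survive.

Step 6
Reactants: 10 5-fluoro-7-(methoxymethoxy)-2,2,8-trimethyl-2H-chromene-6-carboxylic acid
Product: 13 2-(dimethylamino)-5-(methoxymethoxy)-6,8,8-trimethyl-4H,8H-pyrano[2,3-f]chromen-4-one, via acyl imidazolide 11 (not isolated), via β-keto amide lithium enolate 12 (not isolated)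
Conditions: CDI, THF, rt; LiCH2C(O)NMe2 (from MeC(O)NMe2, LiN(iPr)2), THF, −78 °C → rt; then DMF, 90 °C
Reagents that add atoms: N,N-dimethylacetamide, CC(=O)N(C)C
Why: Claisen-type C-acylation of the amide enolate by the acyl imidazolide should give the β-keto amide enolate, whose amide oxygen displaces the fluorine ortho to the ketone by intramolecular SNAr (the chromone closure known for 2-fluoroaroyl 1,3-dicarbonyl compounds), so the pyranone oxygen can only end up on the carbon next to the chromene carbon.

Step 7
Reactants: 13 2-(dimethylamino)-5-(methoxymethoxy)-6,8,8-trimethyl-4H,8H-pyrano[2,3-f]chromen-4-one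
Product: 14 2-(dimethylamino)-5-hydroxy-6,8,8-trimethyl-4H,8H-pyrano[2,3-f]chromen-4-one
Conditions: HCl (3 M aq.), MeOH, 40 °C
Reagents that add atoms: none
Why: Acid-catalysed acetal exchange should remove the MOM group, which is especially labile next to the chromone carbonyl, and give the chelated 5-hydroxyl at a stage where no acid-sensitive benzylic carbinol is present.

Step 8
Reactants: 15 2,5-dimethoxyphenol; 16 3-methylbut-2-enal
Product: 17 5,8-dimethoxy-2,2-dimethyl-2H-chromene
Conditions: PhB(OH)2, AcOH (cat.), toluene, reflux (Dean–Stark)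
Reagents that add atoms: none
Why: Boronic acid-templated ortho-condensation of the phenol with the enal should give an ortho-quinone methide that closes by oxa-6π electrocyclisation (chromenylation), and the single free ortho position fixes the regiochemistry.

Step 9
Reactants: 17 5,8-dimethoxy-2,2-dimethyl-2H-chromene
Product: 18 (3R,4R)-3,4-epoxy-5,8-dimethoxy-2,2-dimethylchromane
Conditions: (R,R)-(salen)MnCl [salen = N,N'-bis(3,5-di-tert-butylsalicylidene)cyclohexane-1,2-diamine dianion] (cat.), NaOCl (aq., pH 11), 4-phenylpyridine N-oxide, CH2Cl2, 0 °C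
Reagents that add atoms: sodium hypochlorite, [Na+].[O-]Cl
Why: Jacobsen epoxidation of the cis-disubstituted aryl-conjugated olefin (2,2-dimethylchromenes are a privileged substrate class) should deliver oxygen to one enantioface under catalyst control and so set C3 and C4 together.

Step 10
Reactants: 18 (3R,4R)-3,4-epoxy-5,8-dimethoxy-2,2-dimethylchromane
Product: 19 (3R,4S)-5,8-dimethoxy-2,2-dimethylchromane-3,4-diol
Conditions: H2SO4 (0.5 M aq.), acetone, 0 °C → rt
Reagents that add atoms: water, O
Why: Acid-catalysed epoxide hydrolysis with water attacking the benzylic C4 anti to the epoxide oxygen (inversion at C4, C3 untouched) should give the trans-diol.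

Step 11
Reactants: 19 (3R,4S)-5,8-dimethoxy-2,2-dimethylchromane-3,4-diol
Product: 20 (3R,4S)-5,8-dimethoxy-2,2-dimethylchromane-3,4-diyl diacetate
Conditions: Ac2O, pyridine, DMAP, rt → 40 °C
Reagents that add atoms: acetic anhydride, CC(=O)OC(C)=O
Why: DMAP-catalysed acylation should protect both secondary hydroxyls without touching either stereocentre, so that the 1,2-diol is not cleaved by the cerium oxidant and the benzylic position is less prone to ionise.

Step 12
Reactants: 20 (3R,4S)-5,8-dimethoxy-2,2-dimethylchromane-3,4-diyl diacetate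
Product: 21 (3R,4S)-2,2-dimethyl-5,8-dioxo-3,4,5,8-tetrahydro-2H-chromene-3,4-diyl diacetate
Conditions: (NH4)2Ce(NO3)6, MeCN/H2O, 0 °C
Reagents that add atoms: water, O
Why: Oxidative demethylation of the para-dimethoxyarene by tetravalent cerium (arene radical cation, ipso attack of water, loss of methanol) should give the para-quinone with the pyran oxygen retained as a ring alkoxy substituent.

Step 13
Reactants: 14 2-(dimethylamino)-5-hydroxy-6,8,8-trimethyl-4H,8H-pyrano[2,3-f]chromen-4-one; 21 (3R,4S)-2,2-dimethyl-5,8-dioxo-3,4,5,8-tetrahydro-2H-chromene-3,4-diyl diacetate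
Product: 23 3,4-di-O-acetate of the target, via hydroquinone Michael adduct 22 (not isolated)
Conditions: AcOH/CH2Cl2, 25 → 40 °C, argon
Reagents that add atoms: none
Why: Proposed new method: 14 is a cyclic tertiary enaminone whose C3 is the nucleophilic α-carbon, so it should add in Michael fashion to the unsubstituted CH=CH side of quinone 21 at C6 (the carbon β to the C8 carbonyl, because the C5 carbonyl is deactivated as a vinylogous ester by the ring oxygen), the adduct tautomerises to hydroquinone 22, and the hydroquinone hydroxyl next to the new C–C bond then adds to the amidinium-like C2 of the protonated chromone and expels dimethylamine (5-exo-trig addition–elimination) to close the furan and leave the other hydroxyl free as 5'-OH; the closest known reaction type is the Nenitzescu-type synthesis of 5-hydroxybenzofurans from acyclic tertiary enaminones and 1,4-benzoquinones in acetic acid, and no stereocentre is formed or touched.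

Step 14
Reactants: 23 3,4-di-O-acetate of the target
Product: 24 target CNP0351839.1
Conditions: K2CO3, MeOH, 0 °C → rt
Reagents that add atoms: none
Why: Zemplén-type transesterification should cleave both acetates by acyl–oxygen fission, so neither carbinol centre is touched and the free trans-diol of the target results.

**Compound list**

1 | 2,6-difluoro-4-hydroxybenzaldehyde | O=Cc1c(F)cc(O)cc1F | starting material
2 | 2,6-difluoro-4-(methoxymethoxy)benzaldehyde | COCOc1cc(F)c(C=O)c(F)c1 | intermediate
3 | 1-chloro-2-methylpropan-2-ol | CC(C)(O)CCl | starting material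
4 | lithium 1-lithio-2-methylpropan-2-olate (LiCH2CMe2OLi) | [Li]CC(C)(C)O[Li] | intermediate
5 | dilithium 1-[2,6-difluoro-4-(methoxymethoxy)phenyl]-3-methylbutane-1,3-diolate (racemic) | COCOc1cc(F)c(C(O[Li])CC(C)(C)O[Li])c(F)c1 | intermediate
6 | 5-fluoro-7-(methoxymethoxy)-2,2-dimethylchroman-4-ol (racemic) | COCOc1cc(F)c2C(O)CC(C)(C)Oc2c1 | intermediate
7 | 5-fluoro-7-(methoxymethoxy)-2,2-dimethyl-2H-chromene | COCOc1cc(F)c2C=CC(C)(C)Oc2c1 | intermediate
8 | lithium (dimethylamino)[5-fluoro-7-(methoxymethoxy)-2,2-dimethyl-2H-chromen-6-yl]methanolate | COCOc1cc2OC(C)(C)C=Cc2c(F)c1C(O[Li])N(C)C | intermediate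
9 | 5-fluoro-7-(methoxymethoxy)-2,2,8-trimethyl-2H-chromene-6-carbaldehyde | COCOc1c(C)c2OC(C)(C)C=Cc2c(F)c1C=O | intermediate
10 | 5-fluoro-7-(methoxymethoxy)-2,2,8-trimethyl-2H-chromene-6-carboxylic acid | COCOc1c(C)c2OC(C)(C)C=Cc2c(F)c1C(=O)O | intermediate
11 | [5-fluoro-7-(methoxymethoxy)-2,2,8-trimethyl-2H-chromen-6-yl](1H-imidazol-1-yl)methanone | COCOc1c(C)c2OC(C)(C)C=Cc2c(F)c1C(=O)n1ccnc1 | intermediate
12 | lithium enolate of 3-[5-fluoro-7-(methoxymethoxy)-2,2,8-trimethyl-2H-chromen-6-yl]-N,N-dimethyl-3-oxopropanamide | COCOc1c(C)c2OC(C)(C)C=Cc2c(F)c1C(O[Li])=CC(=O)N(C)C | intermediate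
13 | 2-(dimethylamino)-5-(methoxymethoxy)-6,8,8-trimethyl-4H,8H-pyrano[2,3-f]chromen-4-one (angular pyranochromone; pyran O on C7, pyran CH=CH on C8) | CN(C)c1cc(=O)c2c(OCOC)c(C)c3OC(C)(C)C=Cc3c2o1 | intermediate
14 | 2-(dimethylamino)-5-hydroxy-6,8,8-trimethyl-4H,8H-pyrano[2,3-f]chromen-4-one | CN(C)c1cc(=O)c2c(O)c(C)c3OC(C)(C)C=Cc3c2o1 | intermediate
15 | 2,5-dimethoxyphenol | COc1ccc(OC)c(O)c1 | starting material
16 | 3-methylbut-2-enal | CC(C)=CC=O | starting material
17 | 5,8-dimethoxy-2,2-dimethyl-2H-chromene | COc1ccc(OC)c2OC(C)(C)C=Cc12 | intermediate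
18 | (3R,4R)-3,4-epoxy-5,8-dimethoxy-2,2-dimethylchromane | COc1ccc(OC)c2OC(C)(C)[C@@H]3O[C@@H]3c12 | intermediate
19 | (3R,4S)-5,8-dimethoxy-2,2-dimethylchromane-3,4-diol (trans) | COc1ccc(OC)c2OC(C)(C)[C@H](O)[C@@H](O)c12 | intermediate
20 | (3R,4S)-5,8-dimethoxy-2,2-dimethylchromane-3,4-diyl diacetate | COc1ccc(OC)c2OC(C)(C)[C@H](OC(C)=O)[C@@H](OC(C)=O)c12 | intermediate
21 | (3R,4S)-2,2-dimethyl-5,8-dioxo-3,4,5,8-tetrahydro-2H-chromene-3,4-diyl diacetate | O=C1C=CC(=O)C2=C1[C@H](OC(C)=O)[C@@H](OC(C)=O)C(C)(C)O2 | intermediate
22 | (3R,4S)-6-[2-(dimethylamino)-5-hydroxy-6,8,8-trimethyl-4-oxo-4H,8H-pyrano[2,3-f]chromen-3-yl]-5,8-dihydroxy-2,2-dimethylchromane-3,4-diyl diacetate | CN(C)c1oc2c3C=CC(C)(C)Oc3c(C)c(O)c2c(=O)c1-c1cc(O)c2OC(C)(C)[C@H](OC(C)=O)[C@@H](OC(C)=O)c2c1O | intermediate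
23 | di-O-acetate of the target at the two carbinol oxygens of the ring B dihydropyran (3R,4S) | Cc1c2c(c3oc4oc5c6c(c(O)cc5c4c(=O)c3c1O)OC(C)(C)[C@H](OC(C)=O)[C@H]6OC(C)=O)C=CC(C)(C)O2 | intermediate
24 | CNP0351839.1: 5,5'-dihydroxy-6-methylcoumaronochromone (benzofuro[2,3-b]chromen-11-one core) with a 2,2-dimethyl-2H-pyran fused at C7(O)–C8 and a (3R,4S)-3,4-dihydroxy-2,2-dimethyl-3,4-dihydro-2H-pyran fused at C4'(O)–C3' | Cc1c2c(c3oc4oc5c6c(c(O)cc5c4c(=O)c3c1O)OC(C)(C)[C@H](O)[C@H]6O)C=CC(C)(C)O2 | target

**Step count and risks**

Total step count: 14. Longest linear sequence: 9 (steps 1–7, 13, 14).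

Steps most likely to fail:

1. Step 13 (Proposed new method). The conjugate addition may be slow because the aminochromone is a weak carbon nucleophile and the alkoxy-quinone a weak acceptor. It may also occur at the other quinone CH, or the adduct hydroquinone may exchange oxidation level with unreacted quinone. A further risk is ionisation at the benzylic acetate in the acidic medium, which would erode the trans configuration. The fallback uses known reactions, sets out from 14 and 20 and comes back at 22. Iodination of 14 at C3 with N-iodosuccinimide would give 2-(dimethylamino)-5-hydroxy-3-iodo-6,8,8-trimethyl-4H,8H-pyrano[2,3-f]chromen-4-one F1. Bromination of 20 para to the ring oxygen with N-bromosuccinimide would give (3R,4S)-6-bromo-5,8-dimethoxy-2,2-dimethylchromane-3,4-diyl diacetate F2, and Miyaura borylation (B2pin2, PdCl2(dppf), KOAc, dioxane) would give the pinacol boronate F3. Suzuki–Miyaura coupling of F1 with F3 (Pd(PPh3)4, CsF, dioxane) would give the 3-aryl-2-(dimethylamino)chromone F4. Oxidative demethylation with (NH4)2Ce(NO3)6 would give the aryl quinone F5, and reduction with Na2S2O4 would give hydroquinone 22, which is closed to 23 in AcOH as in step 13.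

2. Step 2. The ring closure may stall after the carbonyl addition, because the C–F carbon then has no conjugating acceptor. Alternatively, the strongly basic medium may cause loss of fluoride to an aryne or reduction by residual lithium arenide. The fallback sets out from 2 and comes back at 6; it closes the ring through an ortho-ketone-activated SNAr instead. Addition of MeMgBr to 2 would give 1-[2,6-difluoro-4-(methoxymethoxy)phenyl]ethanol F6, and oxidation with Dess–Martin periodinane would give 1-[2,6-difluoro-4-(methoxymethoxy)phenyl]ethanone F7. Aldol addition of its lithium enolate (LiN(iPr)2, THF, −78 °C) to acetone would give 1-[2,6-difluoro-4-(methoxymethoxy)phenyl]-3-hydroxy-3-methylbutan-1-one F8. K2CO3 in DMF would close 5-fluoro-7-(methoxymethoxy)-2,2-dimethylchroman-4-one F9 by displacement of the fluorine ortho to the ketone, and NaBH4 reduction would give 6.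

3. Step 4. The ortho-fluoro aryllithium may lose LiF (aryne formation) if the temperature rises, the second equivalent of base may attack the α-amino alkoxide, or the second metalation may stay incomplete. The fallback sets out from 7 and comes back at 9; it replaces the second lithiation by halogenation and cross-coupling. A single lithiation of 7 (s-BuLi, THF, −78 °C) and DMF quench would give 5-fluoro-7-(methoxymethoxy)-2,2-dimethyl-2H-chromene-6-carbaldehyde F10, which is isolated. Bromination of the one remaining ring position with N-bromosuccinimide would give 8-bromo-5-fluoro-7-(methoxymethoxy)-2,2-dimethyl-2H-chromene-6-carbaldehyde F11, and Suzuki–Miyaura methylation (trimethylboroxine, Pd(PPh3)4, K2CO3, dioxane) would give 9.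

Further compounds

F1 | step 13 | 2-(dimethylamino)-5-hydroxy-3-iodo-6,8,8-trimethyl-4H,8H-pyrano[2,3-f]chromen-4-one | CN(C)c1oc2c3C=CC(C)(C)Oc3c(C)c(O)c2c(=O)c1I
F2 | step 13 | (3R,4S)-6-bromo-5,8-dimethoxy-2,2-dimethylchromane-3,4-diyl diacetate | COc1c(Br)cc(OC)c2OC(C)(C)[C@H](OC(C)=O)[C@@H](OC(C)=O)c12
F3 | step 13 | (3R,4S)-5,8-dimethoxy-2,2-dimethyl-6-(4,4,5,5-tetramethyl-1,3,2-dioxaborolan-2-yl)chromane-3,4-diyl diacetate | COc1c(B3OC(C)(C)C(C)(C)O3)cc(OC)c2OC(C)(C)[C@H](OC(C)=O)[C@@H](OC(C)=O)c12
F4 | step 13 | (3R,4S)-6-[2-(dimethylamino)-5-hydroxy-6,8,8-trimethyl-4-oxo-4H,8H-pyrano[2,3-f]chromen-3-yl]-5,8-dimethoxy-2,2-dimethylchromane-3,4-diyl diacetate | CN(C)c1oc2c3C=CC(C)(C)Oc3c(C)c(O)c2c(=O)c1-c1cc(OC)c2OC(C)(C)[C@H](OC(C)=O)[C@@H](OC(C)=O)c2c1OC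
F5 | step 13 | (3R,4S)-6-[2-(dimethylamino)-5-hydroxy-6,8,8-trimethyl-4-oxo-4H,8H-pyrano[2,3-f]chromen-3-yl]-2,2-dimethyl-5,8-dioxo-3,4,5,8-tetrahydro-2H-chromene-3,4-diyl diacetate | CN(C)c1oc2c3C=CC(C)(C)Oc3c(C)c(O)c2c(=O)c1C1=CC(=O)C2=C(C1=O)[C@H](OC(C)=O)[C@@H](OC(C)=O)C(C)(C)O2
F6 | step 2 | 1-[2,6-difluoro-4-(methoxymethoxy)phenyl]ethanol (racemic) | COCOc1cc(F)c(C(C)O)c(F)c1
F7 | step 2 | 1-[2,6-difluoro-4-(methoxymethoxy)phenyl]ethanone | COCOc1cc(F)c(C(C)=O)c(F)c1
F8 | step 2 | 1-[2,6-difluoro-4-(methoxymethoxy)phenyl]-3-hydroxy-3-methylbutan-1-one | COCOc1cc(F)c(C(=O)CC(C)(C)O)c(F)c1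
F9 | step 2 | 5-fluoro-7-(methoxymethoxy)-2,2-dimethylchroman-4-one | COCOc1cc(F)c2C(=O)CC(C)(C)Oc2c1
F10 | step 4 | 5-fluoro-7-(methoxymethoxy)-2,2-dimethyl-2H-chromene-6-carbaldehyde | COCOc1cc2OC(C)(C)C=Cc2c(F)c1C=O
F11 | step 4 | 8-bromo-5-fluoro-7-(methoxymethoxy)-2,2-dimethyl-2H-chromene-6-carbaldehyde | COCOc1c(Br)c2OC(C)(C)C=Cc2c(F)c1C=O
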